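**Strategy.** The diaryl ether is not made by aryl–O coupling: the ether oxygen is attached to an sp3 carbon by phenoxide alkylation, and ring B is then built around it. In ring B (C1 ether carbon, C2 CH2OH carbon, C4 and C6 OMe carbons) the 1,3-dioxygenation is read as a cyclohexane-1,3-dione and the C2 carbon substituent as a fumarate carboxyl. One Michael–Claisen operation on an aryloxyacetone, in which the ring-A benzoate carries a free ortho phenol and a 2-oxopropoxy group, forges C1–C2 and C4–C5 and closes the ring. Iodine/methanol aromatisation, O-prenylation and chemoselective ester reduction finish the synthesis.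

Key step: step 2

Remark on the chemistry: ring A is the methyl benzoate ring; ring B is numbered C1 (ether carbon), C2 (CH2OH carbon), C3 (CH), C4 (C–OMe), C5 (CH), C6 (C–OMe). Compounds 5 and 6 are written as keto tautomers, although 6 should exist largely as an enol. Compound 6 is racemic with one enantiomer drawn, and 5 is a diastereomer mixture with undefined stereocentres. The four starting materials are taken as purchasable.

Step 1
Reactants: 1 methyl 2,6-dihydroxy-4-methylbenzoate; 2 chloroacetone (1.05 equiv)
Product: 3 methyl 2-hydroxy-4-methyl-6-(2-oxopropoxy)benzoate
Conditions: K2CO3 (1.1 equiv), acetone, reflux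
Reagents that add atoms: none
Why: Williamson ether synthesis in which the carbonate-generated phenoxide displaces chloride from the α-halo ketone; after the first alkylation the remaining hydroxyl is held in a hydrogen bond to the ester carbonyl, which together with one equivalent of electrophile should hold the reaction at the mono-ether.

Step 2
Reactants: 3 methyl 2-hydroxy-4-methyl-6-(2-oxopropoxy)benzoate; 4 dimethyl fumarate (1.5 equiv)
Product: 6 methyl trans-2-[3-hydroxy-2-(methoxycarbonyl)-5-methylphenoxy]-3,5-dioxocyclohexane-1-carboxylate (racemic), via keto diester 5 (not isolated)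
Conditions: NaOMe (3 equiv, added in portions to 3 and 4), MeOH, 0 °C to reflux; then 1 M HCl
Reagents that add atoms: none
Why: Methoxide first converts the phenol of 3 into its phenoxide and then reversibly enolises the ketone toward the more acidic O–CH2–C=O carbon; this enolate adds to the fumarate double bond (Michael addition, C1–C2 bond) to give keto diester 5. Deprotonation of the acetyl methyl group of 5 and attack on the ester carbonyl at the far end of the succinate chain (Claisen condensation, C4–C5 bond) closes ring B as a six-membered carbocycle in a 6-(enolendo)-exo-trig mode, and expulsion of methoxide followed by deprotonation of the new 1,3-dione pulls the preceding equilibria forward. The closest known reaction type is the consecutive Michael–Claisen synthesis of cyclohexane-1,3-diones from a methyl ketone and an α,β-unsaturated ester. C1 and C2 become stereocentres; each bears an acidic hydrogen next to a carbonyl group and epimerises under the alkoxide, so the trans racemate with both substituents pseudo-equatorial is expected under thermodynamic control (no absolute control is needed because both centres are destroyed in step 3). The step needs Michael addition through the oxygen-bearing methylene instead of the methyl group, which rests on the higher acidity of that position under equilibrating conditions, and six-membered instead of five-membered Claisen closure, which follows because attack on the nearer ester would give a more strained cyclopentane-1,3-dione in a reversible reaction. It also needs the ring-A ester to stay out of a Dieckmann-type closure by the C1 carbanion and the aryloxide to resist β-elimination; the ortho phenoxide should secure both by making that ester electron-rich and doubly flanked and the leaving group a dianion, and fumarate is kept in excess so that the enolate is intercepted intermolecularly.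

Step 3
Reactants: 6 methyl trans-2-[3-hydroxy-2-(methoxycarbonyl)-5-methylphenoxy]-3,5-dioxocyclohexane-1-carboxylate
Product: 7 methyl 2-[3-hydroxy-2-(methoxycarbonyl)-5-methylphenoxy]-3,5-dimethoxybenzoate
Conditions: I2 (2 equiv), MeOH, reflux; aq. Na2S2O3 work-up
Reagents that add atoms: methanol, CO
Why: Iodine–methanol oxidative aromatisation of a cyclohexane-1,3-dione, in which the hydrogen iodide formed catalyses conversion of both carbonyl groups into methyl enol ethers, α-iodination and loss of HI supply the missing unsaturation and tautomerisation gives the resorcinol dimethyl ether with both transient stereocentres erased, while the ester-chelated ring-A phenol is not etherified under these acidic conditions.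

Step 4
Reactants: 7 methyl 2-[3-hydroxy-2-(methoxycarbonyl)-5-methylphenoxy]-3,5-dimethoxybenzoate; 8 prenyl bromide (1.3 equiv)
Product: 9 methyl 2-{2-(methoxycarbonyl)-5-methyl-3-[(3-methylbut-2-en-1-yl)oxy]phenoxy}-3,5-dimethoxybenzoate
Conditions: K2CO3 (2 equiv), DMF, 50 °C
Reagents that add atoms: none
Why: Williamson O-alkylation of the only remaining phenol with a reactive allylic bromide; carbonate in a dipolar aprotic solvent favours O- over C-prenylation, and the prenyl group is introduced only now because its alkene would not tolerate iodine in methanol.

Step 5
Reactants: 9 methyl 2-{2-(methoxycarbonyl)-5-methyl-3-[(3-methylbut-2-en-1-yl)oxy]phenoxy}-3,5-dimethoxybenzoate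
Product: 10 methyl 2-[2-(hydroxymethyl)-4,6-dimethoxyphenoxy]-4-methyl-6-[(3-methylbut-2-en-1-yl)oxy]benzoate (target)
Conditions: LiBH4 (1.5–2 equiv), THF, 0 °C to rt; then H2O
Reagents that add atoms: none
Why: Chemoselective ester reduction with lithium borohydride, relying on the inertness of a 2,6-dioxygenated benzoate toward carbonyl addition: the ring-A ester is shielded by two ortho oxygen substituents, whereas the ring-B ester has a free ortho position and should be reduced to the benzylic alcohol, with the prenyl alkene and the aryl ethers untouched.

**Compound list**

1 | methyl 2,6-dihydroxy-4-methylbenzoate | COC(=O)c1c(O)cc(C)cc1O | starting material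
2 | chloroacetone (1-chloropropan-2-one) | CC(=O)CCl | starting material
3 | methyl 2-hydroxy-4-methyl-6-(2-oxopropoxy)benzoate | COC(=O)c1c(O)cc(C)cc1OCC(C)=O | intermediate
4 | dimethyl fumarate (E) | COC(=O)/C=C/C(=O)OC | starting material
5 | dimethyl 2-{1-[3-hydroxy-2-(methoxycarbonyl)-5-methylphenoxy]-2-oxopropyl}butanedioate (keto diester, diastereomer mixture, not isolated) | COC(=O)CC(C(=O)OC)C(Oc1cc(C)cc(O)c1C(=O)OC)C(C)=O | intermediate
6 | methyl trans-2-[3-hydroxy-2-(methoxycarbonyl)-5-methylphenoxy]-3,5-dioxocyclohexane-1-carboxylate (racemic, one enantiomer drawn) | COC(=O)[C@H]1CC(=O)CC(=O)[C@@H]1Oc1cc(C)cc(O)c1C(=O)OC | intermediate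
7 | methyl 2-[3-hydroxy-2-(methoxycarbonyl)-5-methylphenoxy]-3,5-dimethoxybenzoate | COC(=O)c1cc(OC)cc(OC)c1Oc1cc(C)cc(O)c1C(=O)OC | intermediate
8 | prenyl bromide (1-bromo-3-methylbut-2-ene) | CC(C)=CCBr | starting material
9 | methyl 2-{2-(methoxycarbonyl)-5-methyl-3-[(3-methylbut-2-en-1-yl)oxy]phenoxy}-3,5-dimethoxybenzoate | COC(=O)c1cc(OC)cc(OC)c1Oc1cc(C)cc(OCC=C(C)C)c1C(=O)OC | intermediate
10 | methyl 2-[2-(hydroxymethyl)-4,6-dimethoxyphenoxy]-4-methyl-6-[(3-methylbut-2-en-1-yl)oxy]benzoate (achiral) | COC(=O)c1c(OCC=C(C)C)cc(C)cc1Oc1c(CO)cc(OC)cc1OC | target

**Step count.** Total: 5 steps. Longest linear sequence: 5 steps (1 → 3 → 6 → 7 → 9 → 10).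

**Steps most likely to fail, with fallbacks**

Step 2 (key step). The C1 carbanion may close onto the neighbouring ring-A ester (Dieckmann-type benzofuranone formation) before fumarate intercepts it. Alternatively, the aryloxide may be expelled by β-elimination from the adduct, with aromatisation of the new ring. The fallback gives up the annulation and makes the aryl–O bond by copper-catalysed Ullmann coupling. It sets out from 1 and 8: mono-prenylation (K2CO3, acetone, reflux) should give methyl 2-hydroxy-4-methyl-6-[(3-methylbut-2-en-1-yl)oxy]benzoate F1. This phenol is then coupled with purchased methyl 2-bromo-3,5-dimethoxybenzoate F2 (CuI, N,N-dimethylglycine, Cs2CO3, dioxane, about 105 °C), the ortho ester of the bromide assisting the copper insertion. The coupling delivers 9 directly, so the route is rejoined at 9.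

Step 3. Aromatisation may outrun enol-ether formation and leave ring-B phenols incompletely methylated, and the electron-rich rings may be iodinated. The fallback separates oxidation from methylation. It sets out from 6: dehydrogenation over Pd/C in refluxing diglyme should give the resorcinol methyl 3,5-dihydroxy-2-[3-hydroxy-2-(methoxycarbonyl)-5-methylphenoxy]benzoate F3. The two non-chelated ring-B phenols are then methylated with MeI and K2CO3 in acetone at room temperature, where the hydrogen-bonded ring-A hydroxyl reacts much more slowly. This returns to the route at 7.

Step 5. Discrimination between the two esters may be lost (over-reduction), or the reduction of the ortho-aryloxy ester may stall. The fallback differentiates the esters by hydrolysis instead of hydride. It sets out from 9: LiOH in THF/H2O at room temperature should saponify only the ring-B ester, because 2,6-disubstituted benzoates resist acyl-oxygen hydrolysis, giving 2-{2-(methoxycarbonyl)-5-methyl-3-[(3-methylbut-2-en-1-yl)oxy]phenoxy}-3,5-dimethoxybenzoic acid F4. Activation with isobutyl chloroformate and N-methylmorpholine (THF, −10 °C) gives the mixed isobutyl carbonic anhydride F5. Without isolation this is reduced with NaBH4 (aqueous THF, 0 °C), which leaves the methyl ester and the prenyl alkene alone. The route is rejoined at 10.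

**Further compounds**

F1 | step 2 | methyl 2-hydroxy-4-methyl-6-[(3-methylbut-2-en-1-yl)oxy]benzoate | COC(=O)c1c(O)cc(C)cc1OCC=C(C)C
F2 | step 2 | methyl 2-bromo-3,5-dimethoxybenzoate | COC(=O)c1cc(OC)cc(OC)c1Br
F3 | step 3 | methyl 3,5-dihydroxy-2-[3-hydroxy-2-(methoxycarbonyl)-5-methylphenoxy]benzoate | COC(=O)c1cc(O)cc(O)c1Oc1cc(C)cc(O)c1C(=O)OC
F4 | step 5 | 2-{2-(methoxycarbonyl)-5-methyl-3-[(3-methylbut-2-en-1-yl)oxy]phenoxy}-3,5-dimethoxybenzoic acid | OC(=O)c1cc(OC)cc(OC)c1Oc1cc(C)cc(OCC=C(C)C)c1C(=O)OC
F5 | step 5 | mixed isobutyl carbonic anhydride of F4 | CC(C)COC(=O)OC(=O)c1cc(OC)cc(OC)c1Oc1cc(C)cc(OCC=C(C)C)c1C(=O)OC
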